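**Overview**
Retrosynthesis: the glycerol chain is cut first at C7''-C8'' (aldol) and at the ring A oxygen-C8'' bond (phenol alkylation). This leaves a protected core, which is cut at oxolane C3-C4 (radical cyclisation) and at O1-C5 (ether synthesis).
Enabling feature: in the oxolane (O1, C2 bearing ring A, C3, C4, C5H2) the neighbouring carbons C3 and C4 carry a hydroxymethyl and an arylmethyl group. A C3 radical released from a terminal oxirane keeps its oxygen as that CH2OH. Its addition to the alkene of a cinnamyl ether on O1 turns the styryl carbon into that ArCH2.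
Forward order: the oxirane is made on an aryl vinyl carbinol, the benzylic ether joins rings A and B, and the oxolane closes in the key step. The chain then grows from the ring A phenol by O-alkylation and aldol union with the ring C aldehyde, and deprotection ends the route.
Stereochemistry: C2 (S) comes from a Sharpless kinetic resolution. C3 (R) and C4 (R) are set by C2 during the cyclisation, the oxirane centre being lost at the planar radical. C7''/C8'' (S,S, threo) come from (R)-4-benzyloxazolidinone in a boron syn aldol.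

Key step: step 8

Labels: ring A is the aryl on C2, ring B the aryl of the C4 benzyl arm, ring C the aryl of the glycerol chain. C7'' is the carbinol carbon, C8'' the aryloxy carbon and C9'' the CH2OH carbon.
Assumption: the aryloxyacetyl imide is taken to enolise and to choose its face in the boron aldol as alkoxyacetyl and propionyl imides of the same auxiliary do.

Step 1
Reactants: 1 vanillin (4-hydroxy-3-methoxybenzaldehyde)
Product: 2 4-(allyloxy)-3-methoxybenzaldehyde
Conditions: allyl bromide, K2CO3, DMF, rt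
Reagents that add atoms: allyl bromide, C=CCBr
Why: Williamson O-alkylation of an acidic phenol with a reactive allylic halide; allyl is chosen because zerovalent palladium later removes it without touching benzyl or silyl ethers.

Step 2
Reactants: 2 4-(allyloxy)-3-methoxybenzaldehyde
Product: 3 rac-1-[4-(allyloxy)-3-methoxyphenyl]prop-2-en-1-ol
Conditions: CH2=CHMgBr, THF, 0 °C; then aq. NH4Cl
Reagents that add atoms: vinylmagnesium bromide, C=C[Mg]Br
Why: Grignard 1,2-addition to a non-enolisable aldehyde; the carbinol centre forms as a racemate and is resolved in the next step.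

Step 3
Reactants: 3 rac-1-[4-(allyloxy)-3-methoxyphenyl]prop-2-en-1-ol
Product: 4 (R)-[4-(allyloxy)-3-methoxyphenyl][(S)-oxiran-2-yl]methanol (erythro epoxy alcohol)
Conditions: Ti(OiPr)4 (0.15 equiv), D-(−)-diisopropyl tartrate (0.18 equiv), t-BuOOH (0.45 equiv, decane), 4 Å MS, CH2Cl2, −20 °C
Reagents that add atoms: tert-butyl hydroperoxide, CC(C)(C)OO
Why: Sharpless kinetic resolution (Katsuki-Sharpless epoxidation of a secondary allylic alcohol): with the D-(−)-tartrate the (S)-carbinol is the fast-reacting enantiomer and is epoxidised with the usual erythro preference to the (R)-carbinol/(S)-oxirane 4 (the carbinol descriptor changes only because the oxirane carbon outranks the aryl group), while less than half an equivalent of oxidant keeps the enantiomeric purity high and the hydroxyl-free aryl allyl ether alkene stays untouched.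

Step 4
Reactants: 5 4-(benzyloxy)-3-methoxybenzaldehyde
Product: 6 ethyl (E)-3-[4-(benzyloxy)-3-methoxyphenyl]prop-2-enoate
Conditions: (EtO)2P(O)CH2CO2Et, NaH, THF, 0 °C to rt
Reagents that add atoms: triethyl phosphonoacetate, CCOC(=O)CP(=O)(OCC)OCC
Why: Horner-Wadsworth-Emmons olefination with a stabilised phosphonate, which should give the E enoate from an aromatic aldehyde.

Step 5
Reactants: 6 ethyl (E)-3-[4-(benzyloxy)-3-methoxyphenyl]prop-2-enoate
Product: 7 (E)-3-[4-(benzyloxy)-3-methoxyphenyl]prop-2-en-1-ol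
Conditions: iBu2AlH (2.2 equiv), CH2Cl2, −78 to 0 °C; then aq. potassium sodium tartrate
Reagents that add atoms: none
Why: 1,2-reduction of the enoate by a dialkylaluminium hydride gives the allylic alcohol and leaves the alkene and the benzyl ether alone.

Step 6
Reactants: 7 (E)-3-[4-(benzyloxy)-3-methoxyphenyl]prop-2-en-1-ol
Product: 8 (E)-1-(benzyloxy)-4-(3-bromoprop-1-enyl)-2-methoxybenzene
Conditions: PBr3 (0.4 equiv), Et2O, 0 °C; cold aq. NaHCO3 wash, used crude at once
Reagents that add atoms: phosphorus tribromide, BrP(Br)Br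
Why: Bromination of a primary allylic alcohol through its phosphite ester, in which conjugation with ring B keeps the linear E bromide as the only stable isomer; the labile product is not chromatographed.

Step 7
Reactants: 4 (R)-[4-(allyloxy)-3-methoxyphenyl][(S)-oxiran-2-yl]methanol, 8 (E)-1-(benzyloxy)-4-(3-bromoprop-1-enyl)-2-methoxybenzene
Product: 10 (S)-2-[(R)-[4-(allyloxy)-3-methoxyphenyl]{[(E)-3-[4-(benzyloxy)-3-methoxyphenyl]prop-2-enyl]oxy}methyl]oxirane, via sodium alkoxide 9 (not isolated)
Conditions: NaH, THF-DMF (4:1), −10 °C; then 8, Bu4NI (cat.), −10 to 0 °C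
Reagents that add atoms: none
Why: Williamson etherification in which the preformed alkoxide, kept cold in an aprotic medium, attacks the primary carbon of the very reactive cinnamyl bromide faster than it can undergo Payne migration; no stereocentre is touched.

Step 8
Reactants: 10 (S)-2-[(R)-[4-(allyloxy)-3-methoxyphenyl]{[(E)-3-[4-(benzyloxy)-3-methoxyphenyl]prop-2-enyl]oxy}methyl]oxirane
Product: 13 [(2S,3R,4R)-2-[4-(allyloxy)-3-methoxyphenyl]-4-[4-(benzyloxy)-3-methoxybenzyl]oxolan-3-yl]methanol, via beta-titanoxy C3 radical 11 (not isolated), via benzylic titanium alkyl 12 (not isolated)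
Conditions: Cp2TiCl2 (2.5 equiv), Zn dust, THF, rt (green Cp2TiCl); added dropwise to 10 in THF, rt; then 1 M HCl, 0 °C
Reagents that add atoms: none
Why: Cp2TiCl, a trivalent titanium reagent made in the flask from Cp2TiCl2 and Zn, binds the oxirane oxygen and transfers one electron so that the internal C-O bond breaks and the secondary beta-titanoxy radical 11 arises at the future C3; 11 adds to the cinnamyl alkene, a second Cp2TiCl captures the benzylic radical as the tetravalent titanium alkyl 12, and HCl protonates the C-Ti and O-Ti bonds to leave ArCH2 on C4 and CH2OH on C3. The reaction type is the Nugent-RajanBabu reductive epoxide opening with radical cyclisation, which is established for epoxy allyl and cinnamyl ethers with styrene-type acceptors. The oxolane closes 5-exo-trig through the new C3-C4 bond. C3 forms from a planar radical, so the oxirane configuration is erased and only C2 steers: in the chair-like Beckwith-Houk transition state ring A on C2 lies pseudo-equatorial, the CH2OTi arm on the radical carbon turns away from it (2,3-trans, 3R), and the alkene is attacked so that the new benzyl arm ends cis to that arm and trans to ring A (3,4-cis, 4R). The step needs 5-exo over 6-endo closure, cyclisation faster than capture or deoxygenation of 11 by titanium, and 2,3-trans/3,4-cis selection; these are secured by the benzylic stabilisation of the product radical, the short C-O bonds of the 3-oxa tether, dropwise addition of the reductant and the single bulky aryl group next to the radical centre. The aryl allyl ether is out of reach of both radicals and, like the benzyl and methyl ethers, is not reduced by Cp2TiCl.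

Step 9
Reactants: 13 [(2S,3R,4R)-2-[4-(allyloxy)-3-methoxyphenyl]-4-[4-(benzyloxy)-3-methoxybenzyl]oxolan-3-yl]methanol
Product: 14 tert-butyldimethylsilyl ether of 13 at the C3 hydroxymethyl group (2S,3R,4R)
Conditions: TBSCl, imidazole, CH2Cl2, 0 °C to rt
Reagents that add atoms: tert-butyldimethylsilyl chloride, CC(C)(C)[Si](C)(C)Cl
Why: Standard silylation of the only free hydroxyl, which keeps the primary alcohol away from Bu2BOTf in the aldol and is removable with fluoride.

Step 10
Reactants: 14 tert-butyldimethylsilyl ether of 13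
Product: 15 4-[(2S,3R,4R)-4-[4-(benzyloxy)-3-methoxybenzyl]-3-{[(tert-butyldimethylsilyl)oxy]methyl}oxolan-2-yl]-2-methoxyphenol
Conditions: Pd(PPh3)4 (5 mol %), morpholine, THF, rt
Reagents that add atoms: none
Why: Tsuji-Trost-type deallylation in which zerovalent palladium ionises the aryl allyl ether to a pi-allyl complex and the ring A phenoxide while morpholine takes up the allyl group; benzyl and silyl ethers are inert.

Step 11
Reactants: 16 (R)-4-benzyl-1,3-oxazolidin-2-one
Product: 18 (R)-4-benzyl-3-(bromoacetyl)-1,3-oxazolidin-2-one, via lithium oxazolidinone salt 17 (not isolated)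
Conditions: n-BuLi, THF, −78 °C; then BrCH2COBr, −78 to 0 °C
Reagents that add atoms: bromoacetyl bromide, O=C(Br)CBr
Why: N-acylation of the lithiated auxiliary, in which the acyl bromide reacts far faster than the alkyl bromide at low temperature.

Step 12
Reactants: 15 ring A phenol, 18 (R)-4-benzyl-3-(bromoacetyl)-1,3-oxazolidin-2-one
Product: 19 (R)-4-benzyl-3-{[4-[(2S,3R,4R)-4-[4-(benzyloxy)-3-methoxybenzyl]-3-{[(tert-butyldimethylsilyl)oxy]methyl}oxolan-2-yl]-2-methoxyphenoxy]acetyl}-1,3-oxazolidin-2-one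
Conditions: K2CO3, acetone, 0 °C to rt
Reagents that add atoms: none
Why: SN2 O-alkylation of a phenoxide at an alpha-bromo carbonyl carbon, fast enough under mild carbonate conditions to outrun attack at the imide carbonyls; any minor enantiomer of the core becomes a separable diastereomer here.

Step 13
Reactants: 19 aryloxyacetyl imide, 5 4-(benzyloxy)-3-methoxybenzaldehyde
Product: 21 (R)-4-benzyl-3-[(2R,3S)-3-[4-(benzyloxy)-3-methoxyphenyl]-3-hydroxy-2-{4-[(2S,3R,4R)-4-[4-(benzyloxy)-3-methoxybenzyl]-3-{[(tert-butyldimethylsilyl)oxy]methyl}oxolan-2-yl]-2-methoxyphenoxy}propanoyl]-1,3-oxazolidin-2-one, via Z dibutylboron enolate 20 (not isolated)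
Conditions: Bu2BOTf (1.3 equiv), Et3N, CH2Cl2, −78 to 0 °C; then 5, −78 to 0 °C; pH 7 buffer (NaH2PO4/Na2HPO4), MeOH, 30% H2O2, 0 °C
Reagents that add atoms: none
Why: Evans boron syn aldol: soft enolisation gives the Z enolate 20, which reacts through a closed Zimmerman-Traxler chair with opposed imide dipoles so that the benzyl group of the (R)-auxiliary blocks one enolate face, setting C8'' and C7'' together as the syn pair (2R,3S in the adduct) that is the (S,S) threo pair of the target.

Step 14
Reactants: 21 syn aldol adduct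
Product: 22 (1S,2S)-1-[4-(benzyloxy)-3-methoxyphenyl]-2-{4-[(2S,3R,4R)-4-[4-(benzyloxy)-3-methoxybenzyl]-3-{[(tert-butyldimethylsilyl)oxy]methyl}oxolan-2-yl]-2-methoxyphenoxy}propane-1,3-diol
Conditions: LiBH4, H2O (1.1 equiv), Et2O-THF, 0 °C
Reagents that add atoms: none
Why: Reductive removal of the auxiliary, in which hydride attacks the exocyclic imide carbonyl and carries it to CH2OH under cold, weakly basic conditions that avoid retro-aldol and C8'' epimerisation; the C8'' descriptor turns from R to S only through the change in substituent ranking.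

Step 15
Reactants: 22 silylated 1,3-diol
Product: 23 (1S,2S)-1-[4-(benzyloxy)-3-methoxyphenyl]-2-{4-[(2S,3R,4R)-4-[4-(benzyloxy)-3-methoxybenzyl]-3-(hydroxymethyl)oxolan-2-yl]-2-methoxyphenoxy}propane-1,3-diol
Conditions: Bu4NF, THF, 0 °C to rt
Reagents that add atoms: none
Why: Fluoride-driven cleavage of the primary silyl ether, done while both phenols are still benzylated so that the basic medium cannot open a quinone methide pathway at C7''.

Step 16
Reactants: 23 dibenzyl ether triol
Product: 24 (1S,2S)-1-(4-hydroxy-3-methoxyphenyl)-2-{4-[(2S,3R,4R)-4-(4-hydroxy-3-methoxybenzyl)-3-(hydroxymethyl)oxolan-2-yl]-2-methoxyphenoxy}propane-1,3-diol (CNP0226724.1)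
Conditions: H2 (1 atm), 10% Pd/C, EtOAc, rt, stopped as soon as 23 is consumed
Reagents that add atoms: none
Why: Catalytic hydrogenolysis, in which aryl benzyl ethers should cleave much faster than the C7'' benzylic alcohol or the benzylic C2-O1 bond under neutral conditions at atmospheric pressure, as is routine for guaiacylglycerol aryl ethers and oxolane lignans, so all five stereocentres stay untouched.

**Compound list**
1 | vanillin | COc1cc(C=O)ccc1O | starting material
2 | 4-(allyloxy)-3-methoxybenzaldehyde | C=CCOc1ccc(C=O)cc1OC | intermediate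
3 | rac-1-[4-(allyloxy)-3-methoxyphenyl]prop-2-en-1-ol | C=CCOc1ccc(C(O)C=C)cc1OC | intermediate
4 | (R)-[4-(allyloxy)-3-methoxyphenyl][(S)-oxiran-2-yl]methanol | C=CCOc1ccc([C@@H](O)[C@@H]2CO2)cc1OC | intermediate
5 | 4-(benzyloxy)-3-methoxybenzaldehyde | COc1cc(C=O)ccc1OCc1ccccc1 | starting material
6 | ethyl (E)-3-[4-(benzyloxy)-3-methoxyphenyl]prop-2-enoate | CCOC(=O)/C=C/c1ccc(OCc2ccccc2)c(OC)c1 | intermediate
7 | (E)-3-[4-(benzyloxy)-3-methoxyphenyl]prop-2-en-1-ol | COc1cc(/C=C/CO)ccc1OCc1ccccc1 | intermediate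
8 | (E)-1-(benzyloxy)-4-(3-bromoprop-1-enyl)-2-methoxybenzene | COc1cc(/C=C/CBr)ccc1OCc1ccccc1 | intermediate
9 | sodium alkoxide of 4 (not isolated) | [Na+].C=CCOc1ccc([C@@H]([O-])[C@@H]2CO2)cc1OC | intermediate
10 | epoxy cinnamyl ether, (R) at the benzylic carbon, (S) at the oxirane, E alkene | C=CCOc1ccc([C@@H](OC/C=C/c2ccc(OCc3ccccc3)c(OC)c2)[C@@H]2CO2)cc1OC | intermediate
11 | beta-titanoxy C3 radical (not isolated; Cp rings drawn sigma-bound) | C=CCOc1ccc([C@@H](OC/C=C/c2ccc(OCc3ccccc3)c(OC)c2)[CH]CO[Ti](Cl)(C2C=CC=C2)C2C=CC=C2)cc1OC | intermediate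
12 | cyclised benzylic titanium alkyl and titanium alkoxide (not isolated; Cp rings drawn sigma-bound) | COc1cc(C([Ti](Cl)(C2C=CC=C2)C2C=CC=C2)[C@H]2CO[C@H](c3ccc(OCC=C)c(OC)c3)[C@H]2CO[Ti](Cl)(C2C=CC=C2)C2C=CC=C2)ccc1OCc1ccccc1 | intermediate
13 | [(2S,3R,4R)-2-[4-(allyloxy)-3-methoxyphenyl]-4-[4-(benzyloxy)-3-methoxybenzyl]oxolan-3-yl]methanol | COc1cc(C[C@H]2CO[C@H](c3ccc(OCC=C)c(OC)c3)[C@H]2CO)ccc1OCc1ccccc1 | intermediate
14 | primary TBS ether of 13 | COc1cc(C[C@H]2CO[C@H](c3ccc(OCC=C)c(OC)c3)[C@H]2CO[Si](C)(C)C(C)(C)C)ccc1OCc1ccccc1 | intermediate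
15 | ring A phenol, ring B O-benzyl, primary O-TBS (2S,3R,4R) | COc1cc(C[C@H]2CO[C@H](c3ccc(O)c(OC)c3)[C@H]2CO[Si](C)(C)C(C)(C)C)ccc1OCc1ccccc1 | intermediate
16 | (R)-4-benzyl-1,3-oxazolidin-2-one | O=C1N[C@H](Cc2ccccc2)CO1 | starting material
17 | lithium salt of 16 (not isolated) | [Li+].O=C1[N-][C@H](Cc2ccccc2)CO1 | intermediate
18 | (R)-4-benzyl-3-(bromoacetyl)-1,3-oxazolidin-2-one | O=C(CBr)N1C(=O)OC[C@H]1Cc1ccccc1 | intermediate
19 | aryloxyacetyl imide of the core | COc1cc(C[C@H]2CO[C@H](c3ccc(OCC(=O)N4C(=O)OC[C@H]4Cc4ccccc4)c(OC)c3)[C@H]2CO[Si](C)(C)C(C)(C)C)ccc1OCc1ccccc1 | intermediate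
20 | Z dibutylboron enolate of 19 (not isolated) | COc1cc(C[C@H]2CO[C@H](c3ccc(O/C=C(/N4C(=O)OC[C@H]4Cc4ccccc4)OB(CCCC)CCCC)c(OC)c3)[C@H]2CO[Si](C)(C)C(C)(C)C)ccc1OCc1ccccc1 | intermediate
21 | syn aldol adduct (2R,3S in the propanoyl chain) | COc1cc(C[C@H]2CO[C@H](c3ccc(O[C@@H](C(=O)N4C(=O)OC[C@H]4Cc4ccccc4)[C@@H](O)c4ccc(OCc5ccccc5)c(OC)c4)c(OC)c3)[C@H]2CO[Si](C)(C)C(C)(C)C)ccc1OCc1ccccc1 | intermediate
22 | (1S,2S)-1,3-diol, two O-benzyl, one O-TBS | COc1cc(C[C@H]2CO[C@H](c3ccc(O[C@@H](CO)[C@@H](O)c4ccc(OCc5ccccc5)c(OC)c4)c(OC)c3)[C@H]2CO[Si](C)(C)C(C)(C)C)ccc1OCc1ccccc1 | intermediate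
23 | dibenzyl ether of the target | COc1cc(C[C@H]2CO[C@H](c3ccc(O[C@@H](CO)[C@@H](O)c4ccc(OCc5ccccc5)c(OC)c4)c(OC)c3)[C@H]2CO)ccc1OCc1ccccc1 | intermediate
24 | CNP0226724.1 | COc1cc(C[C@H]2CO[C@H](c3ccc(O[C@@H](CO)[C@@H](O)c4ccc(O)c(OC)c4)c(OC)c3)[C@H]2CO)ccc1O | target

**Step count and risks**
Total step count: 16.
Longest linear sequence: 12 steps (1, 2, 3, 7, 8, 9, 10, 12, 13, 14, 15, 16). The branch through steps 4 to 6 is equally long.

Step 8. A second Cp2TiCl may intercept the beta-titanoxy radical before ring closure. Beta-elimination would then deoxygenate the substrate. The 3,4-cis preference may also erode.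
The fallback sets out from 10 and comes back at 14. It generates the same C3 radical without a metal on the neighbouring oxygen.
- Aqueous NaOH in 1,4-dioxane opens the oxirane at its CH2 terminus to the 1,2-diol F1.
- TBSCl and imidazole silylate the primary hydroxyl to the mono-silyl ether F2.
- 1,1'-Thiocarbonyldiimidazole converts the secondary hydroxyl to the O-alkyl imidazole-1-carbothioate F3.
- Bu3SnH with Et3B and air in toluene, at or below rt, cleaves the C-O bond in the Barton-McCombie manner.
- 5-exo closure and hydrogen transfer from the stannane to the benzylic radical should then give 14 directly.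

Step 12. The phenoxide may attack an imide carbonyl of 18 instead of the CH2Br carbon. This would cause acyl transfer and loss of the auxiliary.
The fallback sets out from 15 and comes back at 19. It builds the acyl chain before the auxiliary is attached.
- Ethyl bromoacetate and K2CO3 in acetone give the ethyl aryloxyacetate F4.
- LiOH in THF-H2O gives the aryloxyacetic acid F5.
- Pivaloyl chloride and Et3N give the mixed pivalic anhydride F6.
- F6 acylates the lithium salt 17 at −78 °C to give 19.

Step 16. The C7'' hydroxyl may be lost by hydrogenolysis once ring C is a free phenol, or the oxolane may open reductively at C2-O1.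
The fallback sets out from 19 and comes back at 24. The hydrogenolysis is moved ahead of the aldol, so the benzylic carbinol never meets hydrogen and palladium, and the route ends with fluoride.
- H2 and 10% Pd/C in EtOAc free ring B of 19 to the phenol imide F7.
- TBSCl and imidazole give the bis-silyl imide F8.
- Vanillin 1 is silylated in the same way to 4-(tert-butyldimethylsilyloxy)-3-methoxybenzaldehyde F9.
- Bu2BOTf and Et3N convert F8 to its Z boron enolate F10, which adds to F9 to give the syn aldol adduct F11.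
- LiBH4 gives the tris-silyl 1,3-diol F12.
- Bu4NF buffered with AcOH in THF at 0 °C removes all three silyl groups to give 24.

**Further compounds**
F1 | step 8 | (2S,3R)-3-[4-(allyloxy)-3-methoxyphenyl]-3-{[(E)-3-[4-(benzyloxy)-3-methoxyphenyl]prop-2-enyl]oxy}propane-1,2-diol | C=CCOc1ccc([C@@H](OC/C=C/c2ccc(OCc3ccccc3)c(OC)c2)[C@@H](O)CO)cc1OC
F2 | step 8 | primary TBS ether of F1 | C=CCOc1ccc([C@@H](OC/C=C/c2ccc(OCc3ccccc3)c(OC)c2)[C@@H](O)CO[Si](C)(C)C(C)(C)C)cc1OC
F3 | step 8 | O-alkyl imidazole-1-carbothioate of F2 | C=CCOc1ccc([C@@H](OC/C=C/c2ccc(OCc3ccccc3)c(OC)c2)[C@@H](OC(=S)n2ccnc2)CO[Si](C)(C)C(C)(C)C)cc1OC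
F4 | step 12 | ethyl aryloxyacetate of 15 | COc1cc(C[C@H]2CO[C@H](c3ccc(OCC(=O)OCC)c(OC)c3)[C@H]2CO[Si](C)(C)C(C)(C)C)ccc1OCc1ccccc1
F5 | step 12 | aryloxyacetic acid of 15 | COc1cc(C[C@H]2CO[C@H](c3ccc(OCC(=O)O)c(OC)c3)[C@H]2CO[Si](C)(C)C(C)(C)C)ccc1OCc1ccccc1
F6 | step 12 | mixed pivalic anhydride of F5 | COc1cc(C[C@H]2CO[C@H](c3ccc(OCC(=O)OC(=O)C(C)(C)C)c(OC)c3)[C@H]2CO[Si](C)(C)C(C)(C)C)ccc1OCc1ccccc1
F7 | step 16 | imide 19 with free ring B phenol | COc1cc(C[C@H]2CO[C@H](c3ccc(OCC(=O)N4C(=O)OC[C@H]4Cc4ccccc4)c(OC)c3)[C@H]2CO[Si](C)(C)C(C)(C)C)ccc1O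
F8 | step 16 | bis-TBS imide (ring B O-TBS, primary O-TBS) | COc1cc(C[C@H]2CO[C@H](c3ccc(OCC(=O)N4C(=O)OC[C@H]4Cc4ccccc4)c(OC)c3)[C@H]2CO[Si](C)(C)C(C)(C)C)ccc1O[Si](C)(C)C(C)(C)C
F9 | step 16 | 4-(tert-butyldimethylsilyloxy)-3-methoxybenzaldehyde | COc1cc(C=O)ccc1O[Si](C)(C)C(C)(C)C
F10 | step 16 | Z dibutylboron enolate of F8 | COc1cc(C[C@H]2CO[C@H](c3ccc(O/C=C(/N4C(=O)OC[C@H]4Cc4ccccc4)OB(CCCC)CCCC)c(OC)c3)[C@H]2CO[Si](C)(C)C(C)(C)C)ccc1O[Si](C)(C)C(C)(C)C
F11 | step 16 | tris-TBS syn aldol adduct | COc1cc(C[C@H]2CO[C@H](c3ccc(O[C@@H](C(=O)N4C(=O)OC[C@H]4Cc4ccccc4)[C@@H](O)c4ccc(O[Si](C)(C)C(C)(C)C)c(OC)c4)c(OC)c3)[C@H]2CO[Si](C)(C)C(C)(C)C)ccc1O[Si](C)(C)C(C)(C)C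
F12 | step 16 | tris-TBS (1S,2S)-1,3-diol | COc1cc(C[C@H]2CO[C@H](c3ccc(O[C@@H](CO)[C@@H](O)c4ccc(O[Si](C)(C)C(C)(C)C)c(OC)c4)c(OC)c3)[C@H]2CO[Si](C)(C)C(C)(C)C)ccc1O[Si](C)(C)C(C)(C)C
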